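**Retrosynthetic overview**
1. Target 15 ⇐ pentabenzyl biflavone 14 by hydrogenolysis; 14 ⇐ bis(2'-hydroxychalcone) 12 by one double oxidative cyclization that closes both pyranone rings at once.
2. 12 ⇐ chalcone 8 + 4-(benzyloxy)cinnamic acid 9: Friedel–Crafts cinnamoylation of ring P, with chelation-controlled loss of the one benzyl group (on P2) whose oxygen becomes O1'' of the 8-linked flavone.
3. 8 ⇐ aldehyde 6 + acetophenone 7 (Claisen–Schmidt); 6 ⇐ biaryl phenol 3 by oxidation of the para-methyl group and O-methylation.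
4. Key step: the C3'–C8'' biaryl bond is not made by cross-coupling of two halogenated or metalated flavones, but by anodic dehydrogenative C–H/C–H coupling of creosol 1 with 1,3,5-tris(benzyloxy)benzene 2, before any heterocycle exists.
5. Ring order: rings B and P are joined first, rings A and D are attached as open chalcone arms, and both pyranone rings are formed last, together.

Assumption: the target has no stereocentre and its SMILES defines no axis, so the biaryl axis is taken as configurationally undefined and no enantiocontrol is needed; compounds 2, 7 and 9 are taken as purchasable.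

Labels: unit 1 is the 5,7-dihydroxyflavone whose aryl ring is the dimethoxyphenyl ring B; unit 2 is the apigenin unit. Ring A is the phloroglucinol ring of unit 1. Ring P is the phloroglucinol ring of unit 2, with P1 the biaryl carbon and P2–P6 numbered round the ring. Ring D is the 4-hydroxyphenyl ring.

**Step 1**
Reactants: 1 2-methoxy-4-methylphenol (creosol); 2 1,3,5-tris(benzyloxy)benzene
Product: 3 2-methoxy-4-methyl-6-[2,4,6-tris(benzyloxy)phenyl]phenol
Conditions: boron-doped diamond anode, nickel cathode, undivided cell, 2.8 mA cm−2, 2.0 F mol−1 on 1, Bu3MeN+ MeOSO3− (0.09 M), HFIP/MeOH 82:18, 50 °C; 2 (3 equiv)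
Reagents that add atoms: none
Why: Anodic phenol–arene cross-dehydrogenative coupling, in which the phenol 1 is oxidised first in HFIP and its solvated phenoxyl is trapped by the more nucleophilic arene 2 at the only free ortho/para position of 1 (C6, para being blocked by methyl), while the threefold symmetry of 2 leaves a single possible site; no stereocentre is formed.

**Step 2**
Reactants: 3 2-methoxy-4-methyl-6-[2,4,6-tris(benzyloxy)phenyl]phenol
Product: 5 4-hydroxy-3-methoxy-5-[2,4,6-tris(benzyloxy)phenyl]benzaldehyde, via benzylic alcohol 4 (not isolated)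
Conditions: DDQ (2.2 equiv), 1,4-dioxane/H2O 9:1, rt
Reagents that add atoms: water, O
Why: Quinone-mediated benzylic oxidation of a 2,6-disubstituted para-cresol, in which DDQ takes a hydride from the methyl group para to the free hydroxyl, water adds to give 4, and a second dehydrogenation stops at the aldehyde because the product phenol is now electron-poor; aryl benzyl ethers and the trialkoxyarene are inert to DDQ.

**Step 3**
Reactants: 5 4-hydroxy-3-methoxy-5-[2,4,6-tris(benzyloxy)phenyl]benzaldehyde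
Product: 6 3,4-dimethoxy-5-[2,4,6-tris(benzyloxy)phenyl]benzaldehyde
Conditions: MeI (1.5 equiv), K2CO3, DMF, rt
Reagents that add atoms: iodomethane, CI
Why: Williamson O-methylation of the only free, acidic (vanillin-type) phenol, which installs the 4'-methoxy group of the target.

**Step 4**
Reactants: 6 3,4-dimethoxy-5-[2,4,6-tris(benzyloxy)phenyl]benzaldehyde; 7 1-[2,4-bis(benzyloxy)-6-hydroxyphenyl]ethan-1-one
Product: 8 (2E)-1-[2,4-bis(benzyloxy)-6-hydroxyphenyl]-3-{3,4-dimethoxy-5-[2,4,6-tris(benzyloxy)phenyl]phenyl}prop-2-en-1-one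
Conditions: KOH (50% aq., excess), EtOH/THF, rt, 24–48 h; then dilute HCl
Reagents that add atoms: none
Why: Claisen–Schmidt condensation of a non-enolisable aldehyde with the 2-hydroxyacetophenone enolate, where E1cB dehydration gives the conjugated E-alkene as the thermodynamic product; no stereocentre is formed.

**Step 5**
Reactants: 8 the chalcone from step 4; 9 (2E)-3-[4-(benzyloxy)phenyl]prop-2-enoic acid
Product: 12 (2E)-1-[2,4-bis(benzyloxy)-6-hydroxyphenyl]-3-{3-[2-hydroxy-4,6-bis(benzyloxy)-3-{(2E)-3-[4-(benzyloxy)phenyl]prop-2-enoyl}phenyl]-4,5-dimethoxyphenyl}prop-2-en-1-one, via acid chloride 10 (not isolated), via tris-benzyl ketone 11 (not isolated)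
Conditions: 9, (COCl)2 (1.5 equiv), DMF (cat.), CH2Cl2, rt; crude 10 added to 8 precomplexed with TiCl4 (3 equiv), CH2Cl2, −40 → 0 °C; ice/1 M HCl
Reagents that add atoms: oxalyl chloride, O=C(Cl)C(=O)Cl (its chlorine sits in 10 only and is lost again; 12 is built from 8 and 9 alone)
Why: Friedel–Crafts acylation at P3 (equivalent to P5, the only strongly activated free positions in 8) followed by chelation-controlled ortho-de-O-benzylation by TiCl4, which removes the P2 benzyl group because that oxygen is flanked by both acyl and aryl, twisted out of conjugation and therefore the more Lewis basic partner for the carbonyl-bound titanium, as in the acylation of 1,2,3,5-tetramethoxybenzene to 2-hydroxy-3,4,6-trimethoxyacetophenone; the resulting titanium chelate protects the P4 ether, and both alkenes stay E.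

**Step 6**
Reactants: 12 the bis(2'-hydroxychalcone) from step 5
Product: 14 5,7-bis(benzyloxy)-8-{5-[5,7-bis(benzyloxy)-4-oxo-4H-chromen-2-yl]-2,3-dimethoxyphenyl}-2-[4-(benzyloxy)phenyl]-4H-chromen-4-one, via bis-flavanone 13 (not isolated)
Conditions: I2 (0.2 equiv), DMSO, 130 °C; aq. Na2S2O3 work-up
Reagents that add atoms: none
Why: Two-directional iodine-catalysed oxidative cyclization, in which each 2'-hydroxychalcone closes by oxa-Michael addition and is dehydrogenated by α-iodination and loss of HI with DMSO regenerating I2; ring P can close only through its single free hydroxyl at P2, which fixes the 8-linkage, and the benzyl ether at C5'' prevents Wessely–Moser scrambling; the flavanone stereocentres of 13 are destroyed.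

**Step 7**
Reactants: 14 the pentabenzyl biflavone from step 6
Product: 15 5'-methoxybilobetin, 8-[5-(5,7-dihydroxy-4-oxo-4H-chromen-2-yl)-2,3-dimethoxyphenyl]-5,7-dihydroxy-2-(4-hydroxyphenyl)-4H-chromen-4-one
Conditions: H2 (1 atm), Pd/C (10 wt%), THF/MeOH 1:1, rt
Reagents that add atoms: none
Why: Catalytic hydrogenolysis of the five aryl benzyl ethers under mild conditions that leave the two methyl ethers, the biaryl bond and the conjugated chromone C2=C3 bonds untouched; the product has no stereocentre.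

**Compound list**
1 | 2-methoxy-4-methylphenol (creosol) | Cc1ccc(O)c(OC)c1 | starting material
2 | 1,3,5-tris(benzyloxy)benzene | c1ccc(COc2cc(OCc3ccccc3)cc(OCc3ccccc3)c2)cc1 | starting material
3 | 2-methoxy-4-methyl-6-[2,4,6-tris(benzyloxy)phenyl]phenol | Cc1cc(OC)c(O)c(-c2c(OCc3ccccc3)cc(OCc3ccccc3)cc2OCc2ccccc2)c1 | intermediate
4 | 4-(hydroxymethyl)-2-methoxy-6-[2,4,6-tris(benzyloxy)phenyl]phenol | OCc1cc(OC)c(O)c(-c2c(OCc3ccccc3)cc(OCc3ccccc3)cc2OCc2ccccc2)c1 | intermediate (not isolated)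
5 | 4-hydroxy-3-methoxy-5-[2,4,6-tris(benzyloxy)phenyl]benzaldehyde | O=Cc1cc(OC)c(O)c(-c2c(OCc3ccccc3)cc(OCc3ccccc3)cc2OCc2ccccc2)c1 | intermediate
6 | 3,4-dimethoxy-5-[2,4,6-tris(benzyloxy)phenyl]benzaldehyde | O=Cc1cc(OC)c(OC)c(-c2c(OCc3ccccc3)cc(OCc3ccccc3)cc2OCc2ccccc2)c1 | intermediate
7 | 1-[2,4-bis(benzyloxy)-6-hydroxyphenyl]ethan-1-one | CC(=O)c1c(O)cc(OCc2ccccc2)cc1OCc1ccccc1 | starting material
8 | (2E)-1-[2,4-bis(benzyloxy)-6-hydroxyphenyl]-3-{3,4-dimethoxy-5-[2,4,6-tris(benzyloxy)phenyl]phenyl}prop-2-en-1-one | COc1cc(/C=C/C(=O)c2c(O)cc(OCc3ccccc3)cc2OCc2ccccc2)cc(-c2c(OCc3ccccc3)cc(OCc3ccccc3)cc2OCc2ccccc2)c1OC | intermediate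
9 | (2E)-3-[4-(benzyloxy)phenyl]prop-2-enoic acid | OC(=O)/C=C/c1ccc(OCc2ccccc2)cc1 | starting material
10 | (2E)-3-[4-(benzyloxy)phenyl]prop-2-enoyl chloride | ClC(=O)/C=C/c1ccc(OCc2ccccc2)cc1 | intermediate (not isolated)
11 | (2E)-1-[2,4-bis(benzyloxy)-6-hydroxyphenyl]-3-{3,4-dimethoxy-5-[2,4,6-tris(benzyloxy)-3-{(2E)-3-[4-(benzyloxy)phenyl]prop-2-enoyl}phenyl]phenyl}prop-2-en-1-one | COc1cc(/C=C/C(=O)c2c(O)cc(OCc3ccccc3)cc2OCc2ccccc2)cc(-c2c(OCc3ccccc3)c(C(=O)/C=C/c3ccc(OCc4ccccc4)cc3)c(OCc3ccccc3)cc2OCc2ccccc2)c1OC | intermediate (not isolated)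
12 | (2E)-1-[2,4-bis(benzyloxy)-6-hydroxyphenyl]-3-{3-[2-hydroxy-4,6-bis(benzyloxy)-3-{(2E)-3-[4-(benzyloxy)phenyl]prop-2-enoyl}phenyl]-4,5-dimethoxyphenyl}prop-2-en-1-one | COc1cc(/C=C/C(=O)c2c(O)cc(OCc3ccccc3)cc2OCc2ccccc2)cc(-c2c(O)c(C(=O)/C=C/c3ccc(OCc4ccccc4)cc3)c(OCc3ccccc3)cc2OCc2ccccc2)c1OC | intermediate
13 | 5,7-bis(benzyloxy)-8-{5-[5,7-bis(benzyloxy)-4-oxochroman-2-yl]-2,3-dimethoxyphenyl}-2-[4-(benzyloxy)phenyl]chroman-4-one (mixture of stereoisomers) | COc1cc(C2CC(=O)c3c(OCc4ccccc4)cc(OCc4ccccc4)cc3O2)cc(-c2c(OCc3ccccc3)cc(OCc3ccccc3)c3c2OC(c2ccc(OCc4ccccc4)cc2)CC3=O)c1OC | intermediate (not isolated)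
14 | 5,7-bis(benzyloxy)-8-{5-[5,7-bis(benzyloxy)-4-oxo-4H-chromen-2-yl]-2,3-dimethoxyphenyl}-2-[4-(benzyloxy)phenyl]-4H-chromen-4-one | COc1cc(-c2cc(=O)c3c(OCc4ccccc4)cc(OCc4ccccc4)cc3o2)cc(-c2c(OCc3ccccc3)cc(OCc3ccccc3)c3c(=O)cc(-c4ccc(OCc5ccccc5)cc4)oc23)c1OC | intermediate
15 | 5'-methoxybilobetin | COc1cc(-c2cc(=O)c3c(O)cc(O)cc3o2)cc(-c2c(O)cc(O)c3c(=O)cc(-c4ccc(O)cc4)oc23)c1OC | target

**Totals**
Total step count: 7. Longest linear sequence: 7 steps (1 and 2 to 15).

**Three steps most likely to fail**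

Step 5 (regiochemistry of the debenzylation, P2 versus P4, and chemoselectivity of the acylation). Loss of the P4 benzyl group instead would lead to the 6-linked isomer. Loss of the ring A 6'-benzyl or the P6 benzyl would be harmless.
Fallback: set out from 5 and fix the regiochemistry by geometry instead of by relative Lewis basicity. BCl3 (1.05 equiv, CH2Cl2, −78 → −20 °C) first forms the aryloxydichloroborane at the C4' hydroxyl. This boron can reach only the equivalent P2/P6 benzyloxy groups, never P4, so a proposed chelation-directed de-O-benzylation gives 4-hydroxy-3-[2-hydroxy-4,6-bis(benzyloxy)phenyl]-5-methoxybenzaldehyde F4. Claisen–Schmidt condensation with 7 (excess KOH, EtOH/THF, 50 °C, slower because the aldehyde is a 4-hydroxybenzaldehyde) gives (2E)-1-[2,4-bis(benzyloxy)-6-hydroxyphenyl]-3-{4-hydroxy-3-[2-hydroxy-4,6-bis(benzyloxy)phenyl]-5-methoxyphenyl}prop-2-en-1-one F5. TiCl4-mediated, phenol-directed ortho-acylation with 10 (made from 9 as in step 5) can occur only at P3, the single free position ortho to the P2 hydroxyl. It gives (2E)-1-[2,4-bis(benzyloxy)-6-hydroxyphenyl]-3-{4-hydroxy-3-[2-hydroxy-4,6-bis(benzyloxy)-3-{(2E)-3-[4-(benzyloxy)phenyl]prop-2-enoyl}phenyl]-5-methoxyphenyl}prop-2-en-1-one F6. MeI/K2CO3 in acetone then methylates the only non-chelated phenol (C4'), and the route is rejoined at 12.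

Step 1 (anodic cross-coupling with the bulky, poorly soluble arene 2; homocoupling or over-oxidation).
Fallback: set out from 1 and 2 and make the same bond by cross-coupling. NBS (CH2Cl2, 0 °C) brominates 1 ortho to the hydroxyl to give 2-bromo-6-methoxy-4-methylphenol F1. NBS also monobrominates 2 to give 2-bromo-1,3,5-tris(benzyloxy)benzene F2. Bromine–lithium exchange on F2 (n-BuLi, THF, −78 °C), B(OMe)3 and aqueous acid give [2,4,6-tris(benzyloxy)phenyl]boronic acid F3. Suzuki–Miyaura coupling of F1 with F3 (Pd(OAc)2, SPhos, K3PO4, toluene/H2O, 90 °C) rejoins the route at 3.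

Step 6 (two ring closures at once, one onto the hindered P2 hydroxyl; HI may cleave the peri 5-O-benzyl groups, which is harmless because step 7 removes them anyway).
Fallback: set out from 12 and separate ring closure from dehydrogenation. NaOAc in refluxing EtOH cyclizes both arms by oxa-Michael addition, and the bis-flavanone 13 is isolated. DDQ in refluxing dioxane then dehydrogenates both C2–C3 bonds, and the route is rejoined at 14. This fallback makes no compound outside the list (entry F0).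

**Further compounds**
F1 | step 1 | 2-bromo-6-methoxy-4-methylphenol | Cc1cc(Br)c(O)c(OC)c1
F2 | step 1 | 2-bromo-1,3,5-tris(benzyloxy)benzene | Brc1c(OCc2ccccc2)cc(OCc2ccccc2)cc1OCc1ccccc1
F3 | step 1 | [2,4,6-tris(benzyloxy)phenyl]boronic acid | OB(O)c1c(OCc2ccccc2)cc(OCc2ccccc2)cc1OCc1ccccc1
F4 | step 5 | 4-hydroxy-3-[2-hydroxy-4,6-bis(benzyloxy)phenyl]-5-methoxybenzaldehyde | O=Cc1cc(OC)c(O)c(-c2c(O)cc(OCc3ccccc3)cc2OCc2ccccc2)c1
F5 | step 5 | (2E)-1-[2,4-bis(benzyloxy)-6-hydroxyphenyl]-3-{4-hydroxy-3-[2-hydroxy-4,6-bis(benzyloxy)phenyl]-5-methoxyphenyl}prop-2-en-1-one | COc1cc(/C=C/C(=O)c2c(O)cc(OCc3ccccc3)cc2OCc2ccccc2)cc(-c2c(O)cc(OCc3ccccc3)cc2OCc2ccccc2)c1O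
F6 | step 5 | (2E)-1-[2,4-bis(benzyloxy)-6-hydroxyphenyl]-3-{4-hydroxy-3-[2-hydroxy-4,6-bis(benzyloxy)-3-{(2E)-3-[4-(benzyloxy)phenyl]prop-2-enoyl}phenyl]-5-methoxyphenyl}prop-2-en-1-one | COc1cc(/C=C/C(=O)c2c(O)cc(OCc3ccccc3)cc2OCc2ccccc2)cc(-c2c(O)c(C(=O)/C=C/c3ccc(OCc4ccccc4)cc3)c(OCc3ccccc3)cc2OCc2ccccc2)c1O
F0 | step 6 | none | none
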